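**Retrosynthetic overview**

1. Enabling feature: the 1,2-dioxan-3-ol ring (O1–O2–C3–C4–C5–C6) is the closed tautomer of a γ-hydroperoxy ketone. C3 is a masked acetyl carbon, C4 its enolisable α-carbon, and both ring oxygens hang as one hydroperoxide on the quaternary C6.
2. C4–C5 is therefore made as a carbonyl-condensation bond. The C6 hydroperoxide is acylated with diketene, and the acetoacetyl CH2 (C4) closes onto a C5 aldehyde in an intramolecular reductive Knoevenagel reaction; the perester carbonyl is a traceless tether atom.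
3. Ring order: a temporary six-membered peroxylactone (1,2-dioxan-3-one) first. After C-methylation, saponification and loss of CO2 let the hydroperoxide re-close on the acetyl carbon to give the 1,2-dioxan-3-ol, with C3 and C4 settling by equilibration.
4. C6–OOH comes from invertive perhydrolysis of an (R)-2,2-disubstituted epoxide, itself made by catalytic asymmetric Corey–Chaykovsky methylene transfer to a methyl ketone.
5. Side chain: copper-catalysed asymmetric conjugate methylation of an E-enone (remote methyl centre), Wittig olefination, and a Z-styrene from alkyne semihydrogenation.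

Key step: step 10

Assumption: in the two catalyst-controlled steps (5 and 6) the ligand antipode is taken that gives the product configuration named; the sense of induction of each antipode is to be confirmed on a model substrate.

Step 1
Reactants: 1 7-bromoheptan-1-ol; 2 ethynylbenzene
Product: 3 9-phenylnon-8-yn-1-ol
Conditions: 2 (2.4 equiv), n-BuLi (2.3 equiv), THF, −78 °C; then 1, DMPU, −78 → 50 °C; aq. NH4Cl
Reagents that add atoms: none
Why: SN2 alkylation of a lithium acetylide by a primary alkyl bromide, the hydroxyl group being carried as its lithium alkoxide; no stereocentre is formed.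

Step 2
Reactants: 3 9-phenylnon-8-yn-1-ol
Product: 4 (8Z)-9-phenylnon-8-en-1-ol
Conditions: H2 (1 atm), Pd/CaCO3 poisoned with Pb(OAc)2, quinoline, EtOAc, 23 °C
Reagents that add atoms: none
Why: Cis-selective semihydrogenation of an internal alkyne on lead-poisoned palladium; syn addition of H2 on the surface sets the Z double bond and quinoline suppresses over-reduction.

Step 3
Reactants: 4 (8Z)-9-phenylnon-8-en-1-ol
Product: 5 (8Z)-9-phenylnon-8-enal
Conditions: Dess–Martin periodinane, CH2Cl2, 23 °C
Reagents that add atoms: none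
Why: Dess–Martin oxidation of a primary alcohol to the aldehyde under neutral conditions that leave the Z-styrene untouched.

Step 4
Reactants: 5 (8Z)-9-phenylnon-8-enal; 6 1-(triphenyl-λ5-phosphanylidene)propan-2-one
Product: 7 (3E,11Z)-12-phenyldodeca-3,11-dien-2-one
Conditions: CH2Cl2, 40 °C
Reagents that add atoms: none
Why: Wittig olefination with a carbonyl-stabilised ylide, which should give the E-enone through the more stable anti oxaphosphetane pathway.

Step 5
Reactants: 7 (3E,11Z)-12-phenyldodeca-3,11-dien-2-one
Product: 8 (4R,11Z)-4-methyl-12-phenyldodec-11-en-2-one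
Conditions: MeMgBr, CuBr·SMe2 (5 mol %), (R)-1-[(S)-2-(diphenylphosphino)ferrocenyl]ethyldicyclohexylphosphine or its enantiomer (6 mol %), t-BuOMe, −75 °C
Reagents that add atoms: methylmagnesium bromide, C[Mg]Br
Why: Copper-catalysed enantioselective conjugate addition of a Grignard reagent to an acyclic enone; the chiral ferrocenyl diphosphine–copper complex differentiates the enone faces and sets the methyl-bearing carbon as R under catalyst control, the Z-styrene being inert.

Step 6
Reactants: 8 (4R,11Z)-4-methyl-12-phenyldodec-11-en-2-one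
Product: 9 (2R)-2-methyl-2-[(2R,9Z)-2-methyl-10-phenyldec-9-en-1-yl]oxirane
Conditions: Me3S(O)I, NaH, THF; then 8, LaLi3tris(1,1′-binaphthalene-2,2′-diolate) (5 mol %), tris(2,4,6-trimethoxyphenyl)phosphine oxide (5 mol %), 5 Å MS, THF, 23 °C
Reagents that add atoms: dimethyloxosulfonium methylide, C[S+](C)(=O)[CH2-]
Why: Catalytic asymmetric Corey–Chaykovsky epoxidation of a methyl ketone; the lanthanum–lithium binaphthoxide complex binds ketone and ylide and delivers CH2 to one face of the C=O group, setting the tertiary epoxide carbon as R under catalyst control, with little influence expected from the remote β-methyl centre.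

Step 7
Reactants: 9 (2R)-2-methyl-2-[(2R,9Z)-2-methyl-10-phenyldec-9-en-1-yl]oxirane
Product: 10 (2S,4R,11Z)-2-hydroperoxy-2,4-dimethyl-12-phenyldodec-11-en-1-ol
Conditions: H2O2 (dry, in Et2O), H3PMo12O40 (cat.), Et2O, 23 °C
Reagents that add atoms: hydrogen peroxide, OO
Why: Acid-catalysed perhydrolysis of a 2,2-disubstituted epoxide; H2O2 opens the activated epoxide at the tertiary carbon in a borderline SN2 process with inversion, so the R epoxide carbon becomes the S tertiary hydroperoxide carbon and the CH2 terminus is released as the primary alcohol.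

Step 8
Reactants: 10 (2S,4R,11Z)-2-hydroperoxy-2,4-dimethyl-12-phenyldodec-11-en-1-ol; 11 diketene (4-methylideneoxetan-2-one)
Product: 12 (2S,4R,11Z)-1-hydroxy-2,4-dimethyl-12-phenyldodec-11-en-2-yl 3-oxobutaneperoxoate
Conditions: 11 (1.05 equiv), Et3N (cat.), CH2Cl2, −20 °C
Reagents that add atoms: none
Why: Acylation of a hydroperoxide by ring opening of diketene (perester formation); the more acidic, α-effect OOH group should react before the neopentyl-type primary hydroxyl, and no stereocentre is involved.

Step 9
Reactants: 12 (2S,4R,11Z)-1-hydroxy-2,4-dimethyl-12-phenyldodec-11-en-2-yl 3-oxobutaneperoxoate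
Product: 13 (2S,4R,11Z)-2,4-dimethyl-1-oxo-12-phenyldodec-11-en-2-yl 3-oxobutaneperoxoate
Conditions: Dess–Martin periodinane, CH2Cl2, 0 °C
Reagents that add atoms: none
Why: Dess–Martin oxidation of the primary alcohol to the aldehyde under non-basic conditions, which the perester and the non-enolisable α-quaternary aldehyde should tolerate.

Step 10
Reactants: 13 (2S,4R,11Z)-2,4-dimethyl-1-oxo-12-phenyldodec-11-en-2-yl 3-oxobutaneperoxoate
Product: 15 (6S)-4-acetyl-6-methyl-6-[(2R,9Z)-2-methyl-10-phenyldec-9-en-1-yl]-1,2-dioxan-3-one, via alkylidene peroxylactone 14 (not isolated)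
Conditions: L-proline (10 mol %), diethyl 2,6-dimethyl-1,4-dihydropyridine-3,5-dicarboxylate (Hantzsch ester, 1.2 equiv), CH2Cl2, 23 °C
Reagents that add atoms: none
Why: Proposed new method: the amine catalyst condenses the acetoacetyl CH2 (future C4) with the tethered aldehyde carbon (future C5) in an intramolecular Knoevenagel reaction (aldol addition, then E1cB loss of water) to give the alkylidene β-keto perester 14, and the Hantzsch ester then transfers hydride to its doubly activated C=C bond, so that the C4–C5 bond reaches the saturated level in the same flask. The closest known reaction types are the intramolecular Knoevenagel cyclisation of acetoacetates of hydroxy aldehydes to 3-acyl unsaturated lactones and the amine-catalysed three-component reductive alkylation of active methylene compounds with aldehydes and Hantzsch ester; what is new is that the tether is a perester. The only ring closed is the six-membered peroxylactone O1–O2–C(=O)–C4–C5–C6, formed in a 6-(enolexo)-exo-trig aldol mode by the C4–C5 bond. No lasting stereocentre is created, since C5 becomes CH2 and C4 stays epimerisable until it is reset in step 12, while the quaternary 6S centre has no acidic hydrogen and is not touched. The step needs chemoselective hydride transfer to the alkylidene 1,3-dicarbonyl in the presence of the Z-styrene, the ketone and the O–O bond, which the very electron-poor alkene and the metal-free hydride donor should secure, and it needs cyclisation to outrun aminolysis of the perester, which the six-membered transition state and the weakly nucleophilic amino acid catalyst should secure.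

Step 11
Reactants: 15 (6S)-4-acetyl-6-methyl-6-[(2R,9Z)-2-methyl-10-phenyldec-9-en-1-yl]-1,2-dioxan-3-one
Product: 16 (6S)-4-acetyl-4,6-dimethyl-6-[(2R,9Z)-2-methyl-10-phenyldec-9-en-1-yl]-1,2-dioxan-3-one
Conditions: MeI, K2CO3, acetone, 0 → 23 °C
Reagents that add atoms: iodomethane, CI
Why: C-alkylation of the carbonate-generated enolate of a cyclic β-keto perester with iodomethane (β-dicarbonyl alkylation); the new quaternary centre may form as a mixture because it is erased again in step 12.

Step 12
Reactants: 16 (6S)-4-acetyl-4,6-dimethyl-6-[(2R,9Z)-2-methyl-10-phenyldec-9-en-1-yl]-1,2-dioxan-3-one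
Product: 19 (3S,4R,6S)-3,4,6-trimethyl-6-[(2R,9Z)-2-methyl-10-phenyldec-9-en-1-yl]-1,2-dioxan-3-ol, via keto acid hydroperoxide 17 (not isolated), via hydroperoxy ketone 18 (not isolated)
Conditions: LiOH, THF–H2O, 0 °C; 1 M HCl to pH 3, 23 °C; then DBU (cat.), CH2Cl2, 23 °C
Reagents that add atoms: none
Why: Perester saponification, decarboxylation of the α,α-disubstituted β-keto acid and cyclisation of the γ-hydroperoxy ketone (ring–chain tautomerism) are standard reaction types; because C3 equilibrates through ring opening and C4 through enolisation of the open ketone, the mixture should drain into the chair with 3-OH axial (anomeric effect) and 3-CH3, 4-CH3 and the long C6 substituent equatorial, which is the (3S,4R) arrangement relative to the fixed 6S centre.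

**Compound list**

1 | 7-bromoheptan-1-ol | OCCCCCCCBr | starting material
2 | ethynylbenzene (phenylacetylene) | C#Cc1ccccc1 | starting material
3 | 9-phenylnon-8-yn-1-ol | OCCCCCCCC#Cc1ccccc1 | intermediate
4 | (8Z)-9-phenylnon-8-en-1-ol | OCCCCCCC/C=C\c1ccccc1 | intermediate
5 | (8Z)-9-phenylnon-8-enal | O=CCCCCCC/C=C\c1ccccc1 | intermediate
6 | 1-(triphenyl-λ5-phosphanylidene)propan-2-one | CC(=O)C=P(c1ccccc1)(c1ccccc1)c1ccccc1 | starting material
7 | (3E,11Z)-12-phenyldodeca-3,11-dien-2-one | CC(=O)/C=C/CCCCCC/C=C\c1ccccc1 | intermediate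
8 | (4R,11Z)-4-methyl-12-phenyldodec-11-en-2-one | C[C@H](CCCCCC/C=C\c1ccccc1)CC(C)=O | intermediate
9 | (2R)-2-methyl-2-[(2R,9Z)-2-methyl-10-phenyldec-9-en-1-yl]oxirane | C[C@H](CCCCCC/C=C\c1ccccc1)C[C@]1(C)CO1 | intermediate
10 | (2S,4R,11Z)-2-hydroperoxy-2,4-dimethyl-12-phenyldodec-11-en-1-ol | C[C@H](CCCCCC/C=C\c1ccccc1)C[C@](C)(OO)CO | intermediate
11 | diketene (4-methylideneoxetan-2-one) | C=C1CC(=O)O1 | starting material
12 | (2S,4R,11Z)-1-hydroxy-2,4-dimethyl-12-phenyldodec-11-en-2-yl 3-oxobutaneperoxoate | C[C@H](CCCCCC/C=C\c1ccccc1)C[C@](C)(OOC(=O)CC(C)=O)CO | intermediate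
13 | (2S,4R,11Z)-2,4-dimethyl-1-oxo-12-phenyldodec-11-en-2-yl 3-oxobutaneperoxoate | C[C@H](CCCCCC/C=C\c1ccccc1)C[C@](C)(OOC(=O)CC(C)=O)C=O | intermediate
14 | (6S)-4-acetyl-6-methyl-6-[(2R,9Z)-2-methyl-10-phenyldec-9-en-1-yl]-6H-1,2-dioxin-3-one | C[C@H](CCCCCC/C=C\c1ccccc1)C[C@@]1(C)C=C(C(C)=O)C(=O)OO1 | intermediate
15 | (6S)-4-acetyl-6-methyl-6-[(2R,9Z)-2-methyl-10-phenyldec-9-en-1-yl]-1,2-dioxan-3-one (both C4 epimers) | C[C@H](CCCCCC/C=C\c1ccccc1)C[C@@]1(C)CC(C(C)=O)C(=O)OO1 | intermediate
16 | (6S)-4-acetyl-4,6-dimethyl-6-[(2R,9Z)-2-methyl-10-phenyldec-9-en-1-yl]-1,2-dioxan-3-one (both C4 epimers) | C[C@H](CCCCCC/C=C\c1ccccc1)C[C@@]1(C)CC(C)(C(C)=O)C(=O)OO1 | intermediate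
17 | (4S,6R,13Z)-2-acetyl-4-hydroperoxy-2,4,6-trimethyl-14-phenyltetradec-13-enoic acid (both C2 epimers) | C[C@H](CCCCCC/C=C\c1ccccc1)C[C@](C)(OO)CC(C)(C(C)=O)C(=O)O | intermediate
18 | (5S,7R,14Z)-5-hydroperoxy-3,5,7-trimethyl-15-phenylpentadec-14-en-2-one (both C3 epimers) | C[C@H](CCCCCC/C=C\c1ccccc1)C[C@](C)(OO)CC(C)C(C)=O | intermediate
19 | (3S,4R,6S)-3,4,6-trimethyl-6-[(2R,9Z)-2-methyl-10-phenyldec-9-en-1-yl]-1,2-dioxan-3-ol | C[C@H](CCCCCC/C=C\c1ccccc1)C[C@@]1(C)C[C@@H](C)[C@@](C)(O)OO1 | target

**Step count and risks**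

Total step count: 12. Longest linear sequence: 12 steps (from 1; compounds 2, 6 and 11 are purchased).

The three steps most likely to fail:

Step 10 (carries the label). The amine catalyst or the dihydropyridine may attack the perester (acyl transfer to nitrogen, reduction of the O–O bond) faster than condensation and hydride transfer proceed, or the tertiary perester may ionise with Criegee-type migration. The fallback drops the perester tether and uses known chemistry; it sets out from 10 and comes back to the route at 19. The hydroperoxide is silylated selectively (Et3SiCl, imidazole, CH2Cl2, −20 °C) to (2S,4R,11Z)-2,4-dimethyl-12-phenyl-2-[(triethylsilyl)peroxy]dodec-11-en-1-ol F1. Dess–Martin oxidation gives (2S,4R,11Z)-2,4-dimethyl-12-phenyl-2-[(triethylsilyl)peroxy]dodec-11-enal F2. The amine-catalysed three-component reductive alkylation (Knoevenagel condensation, then Hantzsch ester transfer hydrogenation) with tert-butyl 3-oxobutanoate gives tert-butyl (4S,6R,13Z)-2-acetyl-4,6-dimethyl-14-phenyl-4-[(triethylsilyl)peroxy]tetradec-13-enoate F3. C-methylation (MeI, K2CO3) gives tert-butyl (4S,6R,13Z)-2-acetyl-2,4,6-trimethyl-14-phenyl-4-[(triethylsilyl)peroxy]tetradec-13-enoate F4. CF3CO2H in CH2Cl2 then cleaves the tert-butyl ester and the silyl peroxide, the β-keto acid decarboxylates, and the hydroperoxy ketone closes and equilibrates to 19.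

Step 12. Convergence at C4 may be incomplete: C6 carries two alkyl groups of similar size, so the free-energy gap between the two C4 epimers of the hemiketal may be small, and enolisation of the minor open-chain ketone may be slow. The fallback replaces the single thermodynamic funnel by a separate-and-recycle loop; it sets out from 19 as obtained in step 12 (together with its C4 epimer) and comes back at 19. Ketalisation with MeOH and pyridinium p-toluenesulfonate gives the configurationally fixed methyl peroxyketal (3S,4R,6S)-3-methoxy-3,4,6-trimethyl-6-[(2R,9Z)-2-methyl-10-phenyldec-9-en-1-yl]-1,2-dioxane F5, which is separated by chromatography from its C4 epimer. The epimer fraction is hydrolysed, re-equilibrated with base and fed back, and F5 is hydrolysed with dilute aqueous acid in THF to 19.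

Step 8. Acylation may occur at the primary hydroxyl instead of or as well as at the hydroperoxide, and the acetoacetyl group may shift from the peroxide oxygen to the neighbouring oxygen (1,5-acyl transfer) under the basic catalyst. The fallback separates the two nucleophiles by protection; it sets out from 10 and comes back at 12. Both groups are silylated (Et3SiOTf, 2,6-lutidine) to triethyl{[(2S,4R,11Z)-2,4-dimethyl-12-phenyl-2-[(triethylsilyl)peroxy]dodec-11-en-1-yl]oxy}silane F6. The more labile silyl peroxide is cleaved selectively (K2CO3, MeOH, 0 °C) to triethyl{[(2S,4R,11Z)-2-hydroperoxy-2,4-dimethyl-12-phenyldodec-11-en-1-yl]oxy}silane F7. Diketene then acylates the only free nucleophile to give (2S,4R,11Z)-2,4-dimethyl-12-phenyl-1-[(triethylsilyl)oxy]dodec-11-en-2-yl 3-oxobutaneperoxoate F8, and HF·pyridine removes the silyl ether under acidic conditions, where the acyl shift should be slow, to return 12.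

**Further compounds**

F1 | step 10 | (2S,4R,11Z)-2,4-dimethyl-12-phenyl-2-[(triethylsilyl)peroxy]dodec-11-en-1-ol | C[C@H](CCCCCC/C=C\c1ccccc1)C[C@](C)(OO[Si](CC)(CC)CC)CO
F2 | step 10 | (2S,4R,11Z)-2,4-dimethyl-12-phenyl-2-[(triethylsilyl)peroxy]dodec-11-enal | C[C@H](CCCCCC/C=C\c1ccccc1)C[C@](C)(OO[Si](CC)(CC)CC)C=O
F3 | step 10 | tert-butyl (4S,6R,13Z)-2-acetyl-4,6-dimethyl-14-phenyl-4-[(triethylsilyl)peroxy]tetradec-13-enoate | C[C@H](CCCCCC/C=C\c1ccccc1)C[C@](C)(OO[Si](CC)(CC)CC)CC(C(C)=O)C(=O)OC(C)(C)C
F4 | step 10 | tert-butyl (4S,6R,13Z)-2-acetyl-2,4,6-trimethyl-14-phenyl-4-[(triethylsilyl)peroxy]tetradec-13-enoate | C[C@H](CCCCCC/C=C\c1ccccc1)C[C@](C)(OO[Si](CC)(CC)CC)CC(C)(C(C)=O)C(=O)OC(C)(C)C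
F5 | step 12 | (3S,4R,6S)-3-methoxy-3,4,6-trimethyl-6-[(2R,9Z)-2-methyl-10-phenyldec-9-en-1-yl]-1,2-dioxane | C[C@H](CCCCCC/C=C\c1ccccc1)C[C@@]1(C)C[C@@H](C)[C@@](C)(OC)OO1
F6 | step 8 | triethyl{[(2S,4R,11Z)-2,4-dimethyl-12-phenyl-2-[(triethylsilyl)peroxy]dodec-11-en-1-yl]oxy}silane | C[C@H](CCCCCC/C=C\c1ccccc1)C[C@](C)(OO[Si](CC)(CC)CC)CO[Si](CC)(CC)CC
F7 | step 8 | triethyl{[(2S,4R,11Z)-2-hydroperoxy-2,4-dimethyl-12-phenyldodec-11-en-1-yl]oxy}silane | C[C@H](CCCCCC/C=C\c1ccccc1)C[C@](C)(OO)CO[Si](CC)(CC)CC
F8 | step 8 | (2S,4R,11Z)-2,4-dimethyl-12-phenyl-1-[(triethylsilyl)oxy]dodec-11-en-2-yl 3-oxobutaneperoxoate | C[C@H](CCCCCC/C=C\c1ccccc1)C[C@](C)(OOC(=O)CC(C)=O)CO[Si](CC)(CC)CC
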